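**Plan**

- Retrosynthesis: the eighteen O-alkyl groups are removed last. The ether bonds A–O–B, B–O–C, C–O–D, D–O–E and E–O–F are then cut one at a time from the ring A end, each between a phenol oxygen and a halogenated ring. Ring F is finally cut across three C–C bonds into a chromium alkenylcarbene, one CO ligand and the ethynyl ether of ring G.
- Feature used: in ring F the carbon carrying the middle hydroxyl sits between the carbon with the second hydroxyl and the carbon bound to the ring G oxygen, and para to the carbon whose oxygen leads to ring E. A carbene benzannulation delivers exactly this 1,4-dioxygenated ring with both neighbours of the CO-derived hydroxyl oxygenated.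
- Forward: ring G ynol ether plus carbene close ring F (step 5). The para oxygen arrives as a benzyl ether, so O-methylation of the new hydroxyl and hydrogenolysis expose a single unhindered phenol without passing through a quinone.
- Rings E, D, C and B are then added in that order as bromobenzaldehydes by Ullmann coupling, each formyl group becoming the next phenol by Baeyer–Villiger oxidation. Ring A comes from 2-iodo-1,3,5-trimethoxybenzene, and BBr3 frees all hydroxyls.
- Stereochemistry: the target has no stereocentre and no stereogenic double bond. The alkene geometry of the carbene disappears on aromatisation.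

Key step: step 5

Remark: carbene 12 is drawn as the E isomer, assumed to form by equilibration of the donor–acceptor C=C bond under the acidic exchange conditions of step 4; the geometry is of no consequence because that CH carbon becomes part of the arene.

**Route**

Step 1
Reactants: 1 3,4,5-trimethoxyphenol; 2 trichloroethylene
Product: 3 5-{[(E)-1,2-dichloroethenyl]oxy}-1,2,3-trimethoxybenzene
Conditions: K2CO3, DMF, 70 °C
Reagents that add atoms: none
Why: Base-mediated vinylation of a phenoxide by trichloroethylene (elimination to dichloroacetylene, then anti addition of the phenoxide) is the standard entry to aryl (E)-1,2-dichlorovinyl ethers, and the anti addition fixes the E geometry.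

Step 2
Reactants: 3 5-{[(E)-1,2-dichloroethenyl]oxy}-1,2,3-trimethoxybenzene
Product: 5 5-(ethynyloxy)-1,2,3-trimethoxybenzene, via lithium aryloxyacetylide 4 (not isolated)
Conditions: n-BuLi (2.5 equiv), THF, −78 to −40 °C; MeOH, −78 °C; kept as a cold solution and used at once
Reagents that add atoms: none
Why: Dehydrochlorination to the chloroalkyne followed by chlorine–lithium exchange is the established ynol ether synthesis from 1,2-dichlorovinyl ethers, and cold protonation of the acetylide should give the terminal aryl ethynyl ether, which has no beta hydrogen for a retro-ene loss of ketene.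

Step 3
Reactants: 6 (Z)-1-bromo-2-ethoxyethene; 7 hexacarbonylchromium Cr(CO)6
Product: 10 tetramethylammonium pentacarbonyl[(Z)-3-ethoxy-1-oxidoprop-2-en-1-ylidene]chromate, via (Z)-2-ethoxyvinyllithium 8 (not isolated), via lithium acylate 9 (not isolated)
Conditions: t-BuLi (2 equiv), Et2O, −78 °C; Cr(CO)6, THF, −78 to 0 °C; Me4NBr, H2O, 0 °C
Reagents that add atoms: tetramethylammonium bromide, C[N+](C)(C)C.[Br-]
Why: Bromine–lithium exchange with retention gives the chelation-stabilised beta-lithio enol ether, which adds to a CO ligand in the classical Fischer acylmetalate synthesis, and cation metathesis should give a storable ammonium salt.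

Step 4
Reactants: 10 tetramethylammonium pentacarbonyl[(Z)-3-ethoxy-1-oxidoprop-2-en-1-ylidene]chromate
Product: 12 pentacarbonyl[(E)-1-(benzyloxy)-3-ethoxyprop-2-en-1-ylidene]chromium, via acetoxycarbene complex 11 (not isolated)
Conditions: AcBr, CH2Cl2, −40 °C; BnOH (1.05 equiv), −40 to 0 °C
Reagents that add atoms: benzyl alcohol, OCc1ccccc1
Why: O-Acylation of the acylmetalate gives a highly electrophilic acyloxycarbene that undergoes addition–elimination with the alcohol at the carbene carbon (the acyl halide/alcohol variant of the Fischer carbene synthesis), and the acetic acid set free is expected to equilibrate the push–pull alkene to the E isomer.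

Step 5
Reactants: 12 pentacarbonyl[(E)-1-(benzyloxy)-3-ethoxyprop-2-en-1-ylidene]chromium; 5 5-(ethynyloxy)-1,2,3-trimethoxybenzene
Product: 14 4-(benzyloxy)-2-ethoxy-6-(3,4,5-trimethoxyphenoxy)phenol, via Cr(CO)3 arene complex 13 (not isolated)
Conditions: 5 (1.5 equiv), THF, 50 °C, Ar; then air, rt
Reagents that add atoms: none
Why: Proposed new method: loss of one CO from 12 lets ynol ether 5 bind and insert into the Cr=C bond with its CH carbon joined to the carbene carbon, so that the aryloxy-bearing carbon becomes the new, oxygen-stabilised carbene centre, a regiochemistry favoured both by the steric rule for terminal alkynes and by the polarisation of the ynol ether. CO insertion at that centre gives a chromium-bound dienylketene whose 6π electrocyclisation joins the ketene carbon to the ethoxy-bearing vinyl terminus and closes six-membered ring F in a formal [3+2+1] mode, and tautomerisation of the cyclohexadienone gives the phenol as its Cr(CO)3 complex 13, from which air releases 14. The closest known reactions are the Dötz benzannulation of alkenyl(alkoxy)carbene complexes of zerovalent chromium with terminal alkynes and the thermal CO insertion–cyclisation of dienyl(alkoxy)carbene complexes to ortho-alkoxyphenols; an aryl ethynyl ether paired with a beta-alkoxyalkenyl carbene has not been shown in this role. No stereocentre is formed and the alkene geometry of 12 is erased when its CH carbon becomes aromatic. The step needs regiocontrol (aryloxy next to the new hydroxyl, CH next to the benzyloxy carbon) and CO insertion in preference to cyclopentannulation, which the alkenyl (rather than aryl) carbene, the ether solvent and the moderate temperature should secure.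

Step 6
Reactants: 14 4-(benzyloxy)-2-ethoxy-6-(3,4,5-trimethoxyphenoxy)phenol
Product: 15 5-(benzyloxy)-1-ethoxy-2-methoxy-3-(3,4,5-trimethoxyphenoxy)benzene
Conditions: MeI, K2CO3, DMF, rt
Reagents that add atoms: iodomethane, CI
Why: Williamson O-methylation of the only free phenol, which is flanked by two oxygen substituents but should still react readily with the small electrophile.

Step 7
Reactants: 15 5-(benzyloxy)-1-ethoxy-2-methoxy-3-(3,4,5-trimethoxyphenoxy)benzene
Product: 16 3-ethoxy-4-methoxy-5-(3,4,5-trimethoxyphenoxy)phenol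
Conditions: H2 (1 atm), Pd/C (10 wt%), EtOAc/MeOH, rt
Reagents that add atoms: none
Why: Catalytic hydrogenolysis cleaves the single benzyl ether while methyl, ethyl and diaryl ethers are inert, exposing the unhindered ring F hydroxyl that lies para to the methoxy group.

Step 8
Reactants: 16 3-ethoxy-4-methoxy-5-(3,4,5-trimethoxyphenoxy)phenol; 17 2-bromo-3,4,5-trimethoxybenzaldehyde
Product: 18 2-[3-ethoxy-4-methoxy-5-(3,4,5-trimethoxyphenoxy)phenoxy]-3,4,5-trimethoxybenzaldehyde
Conditions: CuI (10 mol%), N,N-dimethylglycine hydrochloride (30 mol%), Cs2CO3, dioxane, 90 °C, Ar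
Reagents that add atoms: none
Why: Ullmann diaryl ether coupling in which the ortho formyl group activates the C–Br bond and the phenol has two free ortho positions; the formyl group is the latent oxygen for the next ether.

Step 9
Reactants: 18 2-[3-ethoxy-4-methoxy-5-(3,4,5-trimethoxyphenoxy)phenoxy]-3,4,5-trimethoxybenzaldehyde
Product: 20 2-[3-ethoxy-4-methoxy-5-(3,4,5-trimethoxyphenoxy)phenoxy]-3,4,5-trimethoxyphenol, via aryl formate 19 (not isolated)
Conditions: mCPBA, CH2Cl2, 0 °C to rt; aqueous NaHCO3 wash; K2CO3 (cat.), MeOH, rt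
Reagents that add atoms: 3-chloroperoxybenzoic acid (mCPBA), O=C(OO)c1cccc(Cl)c1
Why: Baeyer–Villiger oxidation in which the electron-rich aryl group (ortho aryloxy, para methoxy) migrates in preference to hydrogen, followed by mild methanolysis of the formate to the phenol.

Step 10
Reactants: 20 2-[3-ethoxy-4-methoxy-5-(3,4,5-trimethoxyphenoxy)phenoxy]-3,4,5-trimethoxyphenol; 21 4-bromo-3,5-dimethoxybenzaldehyde
Product: 22 rings G–F–E–D aldehyde (3,5-dimethoxybenzaldehyde carrying at C4 the aryloxy group of phenol 20)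
Conditions: CuI (20 mol%), picolinic acid (40 mol%), K3PO4, DMSO, 100 °C, Ar
Reagents that add atoms: none
Why: Ullmann coupling under the picolinic acid conditions used for hindered diaryl ethers, the para formyl group making the doubly ortho-substituted bromide electron-poor enough to couple.

Step 11
Reactants: 22 rings G–F–E–D aldehyde
Product: 24 rings G–F–E–D phenol (3,5-dimethoxyphenol carrying at C4 the aryloxy group of phenol 20), via aryl formate 23 (not isolated)
Conditions: mCPBA, CH2Cl2, 0 °C to rt; aqueous NaHCO3 wash; K2CO3 (cat.), MeOH, rt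
Reagents that add atoms: 3-chloroperoxybenzoic acid (mCPBA), O=C(OO)c1cccc(Cl)c1
Why: Baeyer–Villiger oxidation with aryl migration assisted by the para aryloxy group, then formate methanolysis, gives a phenol with both ortho positions free.

Step 12
Reactants: 24 rings G–F–E–D phenol; 17 2-bromo-3,4,5-trimethoxybenzaldehyde
Product: 25 rings G–F–E–D–C aldehyde (3,4,5-trimethoxybenzaldehyde carrying at C2 the aryloxy group of phenol 24)
Conditions: CuI (10 mol%), N,N-dimethylglycine hydrochloride (30 mol%), Cs2CO3, dioxane, 90 °C, Ar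
Reagents that add atoms: none
Why: Ullmann coupling of an unhindered phenol with the same ortho-formyl-activated bromide as in step 8.

Step 13
Reactants: 25 rings G–F–E–D–C aldehyde
Product: 27 rings G–F–E–D–C phenol (3,4,5-trimethoxyphenol carrying at C2 the aryloxy group of phenol 24), via aryl formate 26 (not isolated)
Conditions: mCPBA, CH2Cl2, 0 °C to rt; aqueous NaHCO3 wash; K2CO3 (cat.), MeOH, rt
Reagents that add atoms: 3-chloroperoxybenzoic acid (mCPBA), O=C(OO)c1cccc(Cl)c1
Why: Baeyer–Villiger oxidation and formate methanolysis as in step 9, on the same substitution pattern.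

Step 14
Reactants: 27 rings G–F–E–D–C phenol; 28 3-bromo-4,5-dimethoxybenzaldehyde
Product: 29 rings G–F–E–D–C–B aldehyde (4,5-dimethoxybenzaldehyde carrying at C3 the aryloxy group of phenol 27)
Conditions: CuI (20 mol%), picolinic acid (40 mol%), K3PO4, DMSO, 100 °C, Ar
Reagents that add atoms: none
Why: Ullmann coupling of a mono-ortho-substituted phenol with a mono-ortho-substituted aryl bromide, a combination well within the scope of the picolinic acid system.

Step 15
Reactants: 29 rings G–F–E–D–C–B aldehyde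
Product: 31 rings G–F–E–D–C–B phenol (3,4-dimethoxyphenol carrying at C5 the aryloxy group of phenol 27), via aryl formate 30 (not isolated)
Conditions: mCPBA, CH2Cl2, 0 °C to rt; aqueous NaHCO3 wash; K2CO3 (cat.), MeOH, rt
Reagents that add atoms: 3-chloroperoxybenzoic acid (mCPBA), O=C(OO)c1cccc(Cl)c1
Why: Baeyer–Villiger oxidation with migration of the aryl group bearing a para methoxy substituent, then formate methanolysis.

Step 16
Reactants: 31 rings G–F–E–D–C–B phenol; 32 2-iodo-1,3,5-trimethoxybenzene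
Product: 33 protected heptamer (1,3,5-trimethoxybenzene carrying at C2 the aryloxy group of phenol 31; seventeen methyl ethers and one ethyl ether)
Conditions: 32 (3 equiv), CuI (30 mol%), picolinic acid (60 mol%), K3PO4, DMSO, 110 °C, Ar
Reagents that add atoms: none
Why: Ullmann coupling of an unhindered phenol with a hindered, electron-rich aryl iodide, the reaction type long used for methylated phloroglucinol oligomers.

Step 17
Reactants: 33 protected heptamer
Product: 34 CNP0137585.0 (target heptamer with eighteen free hydroxyls)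
Conditions: BBr3 (about 3 equiv per ether), CH2Cl2, −78 °C to rt; H2O, 0 °C; work-up and chromatography under Ar
Reagents that add atoms: none
Why: Lewis acid ether cleavage by BBr3 removes all methyl ethers and the ethyl ether by bromide attack at the alkyl carbon, while the six diaryl ether bonds offer no such pathway and should survive.

**Compound list**

1 | 3,4,5-trimethoxyphenol | COc1cc(O)cc(OC)c1OC | starting material
2 | trichloroethylene | ClC=C(Cl)Cl | starting material
3 | 5-{[(E)-1,2-dichloroethenyl]oxy}-1,2,3-trimethoxybenzene | COc1cc(O/C(Cl)=C\Cl)cc(OC)c1OC | intermediate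
4 | lithium (3,4,5-trimethoxyphenoxy)acetylide | [Li]C#COc1cc(OC)c(OC)c(OC)c1 | intermediate (not isolated)
5 | 5-(ethynyloxy)-1,2,3-trimethoxybenzene | C#COc1cc(OC)c(OC)c(OC)c1 | intermediate
6 | (Z)-1-bromo-2-ethoxyethene | CCO/C=C\Br | starting material
7 | hexacarbonylchromium Cr(CO)6 | O=C=[Cr](=C=O)(=C=O)(=C=O)(=C=O)=C=O | starting material
8 | (Z)-2-ethoxyvinyllithium | CCO/C=C\[Li] | intermediate (not isolated)
9 | lithium pentacarbonyl[(Z)-3-ethoxy-1-oxidoprop-2-en-1-ylidene]chromate (lithium acylate) | CCO/C=C\C([O-])=[Cr](=C=O)(=C=O)(=C=O)(=C=O)=C=O.[Li+] | intermediate (not isolated)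
10 | tetramethylammonium pentacarbonyl[(Z)-3-ethoxy-1-oxidoprop-2-en-1-ylidene]chromate | CCO/C=C\C([O-])=[Cr](=C=O)(=C=O)(=C=O)(=C=O)=C=O.C[N+](C)(C)C | intermediate
11 | pentacarbonyl[(Z)-1-(acetyloxy)-3-ethoxyprop-2-en-1-ylidene]chromium | CCO/C=C\C(OC(C)=O)=[Cr](=C=O)(=C=O)(=C=O)(=C=O)=C=O | intermediate (not isolated)
12 | pentacarbonyl[(E)-1-(benzyloxy)-3-ethoxyprop-2-en-1-ylidene]chromium | CCO/C=C/C(OCc1ccccc1)=[Cr](=C=O)(=C=O)(=C=O)(=C=O)=C=O | intermediate
13 | tricarbonyl{η6-[4-(benzyloxy)-2-ethoxy-6-(3,4,5-trimethoxyphenoxy)phenol]}chromium, Cr(CO)3 on the new ring, written as an adduct | CCOc1cc(OCc2ccccc2)cc(Oc2cc(OC)c(OC)c(OC)c2)c1O.O=C=[Cr](=C=O)=C=O | intermediate (not isolated)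
14 | 4-(benzyloxy)-2-ethoxy-6-(3,4,5-trimethoxyphenoxy)phenol | CCOc1cc(OCc2ccccc2)cc(Oc2cc(OC)c(OC)c(OC)c2)c1O | intermediate
15 | 5-(benzyloxy)-1-ethoxy-2-methoxy-3-(3,4,5-trimethoxyphenoxy)benzene | CCOc1cc(OCc2ccccc2)cc(Oc2cc(OC)c(OC)c(OC)c2)c1OC | intermediate
16 | 3-ethoxy-4-methoxy-5-(3,4,5-trimethoxyphenoxy)phenol | CCOc1cc(O)cc(Oc2cc(OC)c(OC)c(OC)c2)c1OC | intermediate
17 | 2-bromo-3,4,5-trimethoxybenzaldehyde | COc1cc(C=O)c(Br)c(OC)c1OC | starting material
18 | 2-[3-ethoxy-4-methoxy-5-(3,4,5-trimethoxyphenoxy)phenoxy]-3,4,5-trimethoxybenzaldehyde | CCOc1cc(Oc2c(C=O)cc(OC)c(OC)c2OC)cc(Oc2cc(OC)c(OC)c(OC)c2)c1OC | intermediate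
19 | 2-[3-ethoxy-4-methoxy-5-(3,4,5-trimethoxyphenoxy)phenoxy]-3,4,5-trimethoxyphenyl formate | CCOc1cc(Oc2c(OC=O)cc(OC)c(OC)c2OC)cc(Oc2cc(OC)c(OC)c(OC)c2)c1OC | intermediate (not isolated)
20 | 2-[3-ethoxy-4-methoxy-5-(3,4,5-trimethoxyphenoxy)phenoxy]-3,4,5-trimethoxyphenol | CCOc1cc(Oc2c(O)cc(OC)c(OC)c2OC)cc(Oc2cc(OC)c(OC)c(OC)c2)c1OC | intermediate
21 | 4-bromo-3,5-dimethoxybenzaldehyde | COc1cc(C=O)cc(OC)c1Br | starting material
22 | 3,5-dimethoxy-4-{2-[3-ethoxy-4-methoxy-5-(3,4,5-trimethoxyphenoxy)phenoxy]-3,4,5-trimethoxyphenoxy}benzaldehyde (rings G–F–E–D aldehyde) | CCOc1cc(Oc2c(Oc3c(OC)cc(C=O)cc3OC)cc(OC)c(OC)c2OC)cc(Oc2cc(OC)c(OC)c(OC)c2)c1OC | intermediate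
23 | formate ester of phenol 24 | CCOc1cc(Oc2c(Oc3c(OC)cc(OC=O)cc3OC)cc(OC)c(OC)c2OC)cc(Oc2cc(OC)c(OC)c(OC)c2)c1OC | intermediate (not isolated)
24 | 3,5-dimethoxy-4-{2-[3-ethoxy-4-methoxy-5-(3,4,5-trimethoxyphenoxy)phenoxy]-3,4,5-trimethoxyphenoxy}phenol (rings G–F–E–D phenol) | CCOc1cc(Oc2c(Oc3c(OC)cc(O)cc3OC)cc(OC)c(OC)c2OC)cc(Oc2cc(OC)c(OC)c(OC)c2)c1OC | intermediate
25 | rings G–F–E–D–C aldehyde: 3,4,5-trimethoxybenzaldehyde with the aryloxy group of 24 at C2 | CCOc1cc(Oc2c(Oc3c(OC)cc(Oc4c(C=O)cc(OC)c(OC)c4OC)cc3OC)cc(OC)c(OC)c2OC)cc(Oc2cc(OC)c(OC)c(OC)c2)c1OC | intermediate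
26 | formate ester of phenol 27 | CCOc1cc(Oc2c(Oc3c(OC)cc(Oc4c(OC=O)cc(OC)c(OC)c4OC)cc3OC)cc(OC)c(OC)c2OC)cc(Oc2cc(OC)c(OC)c(OC)c2)c1OC | intermediate (not isolated)
27 | rings G–F–E–D–C phenol: 3,4,5-trimethoxyphenol with the aryloxy group of 24 at C2 | CCOc1cc(Oc2c(Oc3c(OC)cc(Oc4c(O)cc(OC)c(OC)c4OC)cc3OC)cc(OC)c(OC)c2OC)cc(Oc2cc(OC)c(OC)c(OC)c2)c1OC | intermediate
28 | 3-bromo-4,5-dimethoxybenzaldehyde | COc1cc(C=O)cc(Br)c1OC | starting material
29 | rings G–F–E–D–C–B aldehyde: 4,5-dimethoxybenzaldehyde with the aryloxy group of 27 at C3 | CCOc1cc(Oc2c(Oc3c(OC)cc(Oc4c(Oc5cc(C=O)cc(OC)c5OC)cc(OC)c(OC)c4OC)cc3OC)cc(OC)c(OC)c2OC)cc(Oc2cc(OC)c(OC)c(OC)c2)c1OC | intermediate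
30 | formate ester of phenol 31 | CCOc1cc(Oc2c(Oc3c(OC)cc(Oc4c(Oc5cc(OC=O)cc(OC)c5OC)cc(OC)c(OC)c4OC)cc3OC)cc(OC)c(OC)c2OC)cc(Oc2cc(OC)c(OC)c(OC)c2)c1OC | intermediate (not isolated)
31 | rings G–F–E–D–C–B phenol: 3,4-dimethoxyphenol with the aryloxy group of 27 at C5 | CCOc1cc(Oc2c(Oc3c(OC)cc(Oc4c(Oc5cc(O)cc(OC)c5OC)cc(OC)c(OC)c4OC)cc3OC)cc(OC)c(OC)c2OC)cc(Oc2cc(OC)c(OC)c(OC)c2)c1OC | intermediate
32 | 2-iodo-1,3,5-trimethoxybenzene | COc1cc(OC)c(I)c(OC)c1 | starting material
33 | protected heptamer: 1,3,5-trimethoxybenzene with the aryloxy group of 31 at C2 | CCOc1cc(Oc2c(Oc3c(OC)cc(Oc4c(Oc5cc(Oc6c(OC)cc(OC)cc6OC)cc(OC)c5OC)cc(OC)c(OC)c4OC)cc3OC)cc(OC)c(OC)c2OC)cc(Oc2cc(OC)c(OC)c(OC)c2)c1OC | intermediate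
34 | CNP0137585.0 | Oc1cc(O)c(Oc2cc(O)c(O)c(Oc3cc(O)c(O)c(O)c3Oc3cc(O)c(Oc4cc(O)c(O)c(O)c4Oc4cc(O)c(O)c(Oc5cc(O)c(O)c(O)c5)c4)c(O)c3)c2)c(O)c1 | target

**Step count and risks**

Total step count: 17. Longest linear sequence: 15 steps (steps 3, 4 and 5 to 17 from 6 and 7; equally steps 1, 2 and 5 to 17 from 1).

Steps most likely to fail:

1. Step 5, the one step beyond established substrate scope. The electron-rich ynol ether may insert and then stall at an oxygen-stabilised carbene before CO insertion, or it may be consumed by cyclopentannulation, cycloaddition to the carbene or oligomerisation. Fallback by known chemistry, setting out from 1 and returning at 16: commercial 3-bromo-5-ethoxy-4-hydroxybenzaldehyde is O-methylated (MeI, K2CO3, DMF) to 3-bromo-5-ethoxy-4-methoxybenzaldehyde F1. Ullmann coupling of F1 with phenol 1 (CuI, N,N-dimethylglycine hydrochloride, Cs2CO3, dioxane, 90 °C) should give 3-ethoxy-4-methoxy-5-(3,4,5-trimethoxyphenoxy)benzaldehyde F2. Baeyer–Villiger oxidation with mCPBA through 3-ethoxy-4-methoxy-5-(3,4,5-trimethoxyphenoxy)phenyl formate F3 and methanolysis (K2CO3, MeOH) then give phenol 16, so steps 1 to 7 are bypassed.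

2. Step 4. Conjugate addition of benzyl alcohol or bromide to the push–pull alkene, or thermal decay of the acyloxycarbene before alcoholysis, may erode the alkoxy exchange. Fallback, setting out from 10 and returning at 14: direct O-methylation of 10 (Me3OBF4, CH2Cl2/H2O, 0 °C) should give pentacarbonyl[(Z)-3-ethoxy-1-methoxyprop-2-en-1-ylidene]chromium F4. Benzannulation of F4 with 5 under the conditions of step 5 should pass through the Cr(CO)3 arene complex F5 and give, after exposure to air, 2-ethoxy-4-methoxy-6-(3,4,5-trimethoxyphenoxy)phenol F6. Oxidation of this 4-methoxyphenol with PhI(OAc)2 in MeCN/H2O should give 2-ethoxy-6-(3,4,5-trimethoxyphenoxy)cyclohexa-2,5-diene-1,4-dione F7, and Na2S2O4 reduction 2-ethoxy-6-(3,4,5-trimethoxyphenoxy)benzene-1,4-diol F8. Benzylation with one equivalent of BnBr (K2CO3, acetone) should take place at the hydroxyl flanked by two hydrogens and give 14.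

3. Step 16. Sluggish reaction of the doubly ortho-substituted, electron-rich iodide at copper may let protodeiodination and oxidative decay of the phenolate win. Fallback, setting out from 31 and returning at 33: ring A is built from the activated bromide 21 instead. Ullmann coupling of 31 with 21 under the conditions of step 10 should give the heptamer aldehyde F9 (3,5-dimethoxybenzaldehyde carrying the aryloxy group of 31 at C4). Baeyer–Villiger oxidation with mCPBA through the formate F10 and methanolysis give the heptamer phenol F11, and O-methylation (MeI, K2CO3, DMF) gives 33.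

**Further compounds**

F1 | step 5 | 3-bromo-5-ethoxy-4-methoxybenzaldehyde | CCOc1cc(C=O)cc(Br)c1OC
F2 | step 5 | 3-ethoxy-4-methoxy-5-(3,4,5-trimethoxyphenoxy)benzaldehyde | CCOc1cc(C=O)cc(Oc2cc(OC)c(OC)c(OC)c2)c1OC
F3 | step 5 | 3-ethoxy-4-methoxy-5-(3,4,5-trimethoxyphenoxy)phenyl formate | CCOc1cc(OC=O)cc(Oc2cc(OC)c(OC)c(OC)c2)c1OC
F4 | step 4 | pentacarbonyl[(Z)-3-ethoxy-1-methoxyprop-2-en-1-ylidene]chromium | CCO/C=C\C(OC)=[Cr](=C=O)(=C=O)(=C=O)(=C=O)=C=O
F5 | step 4 | tricarbonyl{η6-[2-ethoxy-4-methoxy-6-(3,4,5-trimethoxyphenoxy)phenol]}chromium, written as an adduct | CCOc1cc(OC)cc(Oc2cc(OC)c(OC)c(OC)c2)c1O.O=C=[Cr](=C=O)=C=O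
F6 | step 4 | 2-ethoxy-4-methoxy-6-(3,4,5-trimethoxyphenoxy)phenol | CCOc1cc(OC)cc(Oc2cc(OC)c(OC)c(OC)c2)c1O
F7 | step 4 | 2-ethoxy-6-(3,4,5-trimethoxyphenoxy)cyclohexa-2,5-diene-1,4-dione | CCOC1=CC(=O)C=C(Oc2cc(OC)c(OC)c(OC)c2)C1=O
F8 | step 4 | 2-ethoxy-6-(3,4,5-trimethoxyphenoxy)benzene-1,4-diol | CCOc1cc(O)cc(Oc2cc(OC)c(OC)c(OC)c2)c1O
F9 | step 16 | heptamer aldehyde: 3,5-dimethoxybenzaldehyde with the aryloxy group of 31 at C4 | CCOc1cc(Oc2c(Oc3c(OC)cc(Oc4c(Oc5cc(Oc6c(OC)cc(C=O)cc6OC)cc(OC)c5OC)cc(OC)c(OC)c4OC)cc3OC)cc(OC)c(OC)c2OC)cc(Oc2cc(OC)c(OC)c(OC)c2)c1OC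
F10 | step 16 | formate ester of heptamer phenol F11 | CCOc1cc(Oc2c(Oc3c(OC)cc(Oc4c(Oc5cc(Oc6c(OC)cc(OC=O)cc6OC)cc(OC)c5OC)cc(OC)c(OC)c4OC)cc3OC)cc(OC)c(OC)c2OC)cc(Oc2cc(OC)c(OC)c(OC)c2)c1OC
F11 | step 16 | heptamer phenol: 3,5-dimethoxyphenol with the aryloxy group of 31 at C4 | CCOc1cc(Oc2c(Oc3c(OC)cc(Oc4c(Oc5cc(Oc6c(OC)cc(O)cc6OC)cc(OC)c5OC)cc(OC)c(OC)c4OC)cc3OC)cc(OC)c(OC)c2OC)cc(Oc2cc(OC)c(OC)c(OC)c2)c1OC
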